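**Retrosynthetic overview**

- The strategy rests on ring B (the benzoate ring). Its ether oxygen on C1' and methoxy oxygen on C3' are meta to each other with C2'–H and C4'–H between and beside them, and its two carbon substituents sit on adjacent carbons (pentanoyl on C5', methyl ester on C6'). C1'–C4' therefore map onto a 1,3-dioxygenated cyclohexa-1,3-diene and C5'–C6' onto an alkynoate.
- Last operations: acid cleavage of two methoxymethyl ethers and one dioxolane, preceded by exchange of silicon for methyl on the C3' oxygen.
- Key disconnection: ring B is opened at C4'–C5' and C6'–C1' (Alder–Rickert retron) to a 1-aryloxy-3-silyloxycyclohexa-1,3-diene and a ketal-masked 4-oxo-alk-2-ynoate; the two remaining ring carbons of the diene leave as ethene.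
- The diene comes from a 3-aryloxycyclohex-2-enone, made from the ring A phenol (olivetol: formylation, protection, Baeyer–Villiger) and 3-chlorocyclohex-2-enone. The alkynoate comes from hept-1-yn-3-ol (oxidation, ketalization, carboxylation).
- Ring order: ring A is bought with olivetol; ring B is the only ring built and is formed in the key step, so the hindered diaryl ether is never made by coupling two arenes.

Key step: step 10

Remark: the target has no stereocentre; hept-1-yn-3-ol is used as the racemate and its stereocentre is removed by oxidation. Ring B is numbered C1' (ether carbon), C3' (methoxy carbon), C5' (pentanoyl carbon), C6' (ester carbon).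

**Route**

Step 1
Reactants: 1 olivetol (5-pentylbenzene-1,3-diol)
Product: 3 2,4-dihydroxy-6-pentylbenzaldehyde, via aryl iminium chloride 2 (not isolated)
Conditions: POCl3, DMF, 0 °C → rt; then H2O, 50 °C
Reagents that add atoms: N,N-dimethylformamide, CN(C)C=O; water, O
Why: Vilsmeier–Haack formylation attacks the resorcinol position para to one hydroxyl and ortho to the other (C4 of olivetol) in preference to the more hindered C2 between the two hydroxyls, which places the formyl carbon on the ring carbon that later carries the ether oxygen of ring A.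

Step 2
Reactants: 3 2,4-dihydroxy-6-pentylbenzaldehyde
Product: 5 2,4-bis(methoxymethoxy)-6-pentylbenzaldehyde, via disodium diphenolate 4 (not isolated)
Conditions: NaH, DMF, 0 °C; then MOMCl, 0 °C → rt
Reagents that add atoms: chloromethyl methyl ether, COCCl
Why: Williamson-type O-alkylation of the fully deprotonated diphenolate, in which deprotonation breaks the hydrogen bond of the ortho hydroxyl to the aldehyde so that both phenols are capped as methoxymethyl acetals that tolerate the later basic, fluoride and thermal steps.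

Step 3
Reactants: 5 2,4-bis(methoxymethoxy)-6-pentylbenzaldehyde
Product: 7 2,4-bis(methoxymethoxy)-6-pentylphenol, via aryl formate 6 (not isolated)
Conditions: mCPBA, CH2Cl2, 0 °C → rt; then (after NaHCO3 wash) K2CO3 (cat.), MeOH, rt
Reagents that add atoms: 3-chloroperoxybenzoic acid, OOC(=O)c1cccc(Cl)c1
Why: Baeyer–Villiger (Dakin-type) oxidation, in which the electron-rich aryl group migrates in preference to hydrogen to give the aryl formate, followed by base-catalysed methanolysis of the formate to the phenol.

Step 4
Reactants: 8 cyclohexane-1,3-dione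
Product: 9 3-chlorocyclohex-2-en-1-one
Conditions: (COCl)2, DMF (cat.), CH2Cl2, 0 °C → rt
Reagents that add atoms: oxalyl chloride, O=C(Cl)C(=O)Cl
Why: Activation of the enol oxygen of the 1,3-diketone as a chlorooxalate and addition–elimination by chloride gives the vinylogous acid chloride, a standard conversion of cyclic 1,3-diones.

Step 5
Reactants: 7 2,4-bis(methoxymethoxy)-6-pentylphenol; 9 3-chlorocyclohex-2-en-1-one
Product: 10 3-[2,4-bis(methoxymethoxy)-6-pentylphenoxy]cyclohex-2-en-1-one
Conditions: K2CO3, DMF, 60 °C, argon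
Reagents that add atoms: none
Why: Addition–elimination at the beta carbon of the vinylogous acid chloride (vinylogous nucleophilic acyl substitution) by the phenoxide, whose ortho and para positions are all substituted so that only O-attack is possible, forms the hindered aryl–O–C bond on an unhindered sp2 carbon before ring B exists.

Step 6
Reactants: 10 3-[2,4-bis(methoxymethoxy)-6-pentylphenoxy]cyclohex-2-en-1-one
Product: 12 1-[2,4-bis(methoxymethoxy)-6-pentylphenoxy]-3-[(tert-butyldimethylsilyl)oxy]cyclohexa-1,3-diene, via lithium dienolate 11 (not isolated)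
Conditions: LiN(i-Pr)2, THF, –78 °C; then TBSCl, DMPU, –78 → 0 °C
Reagents that add atoms: tert-butyldimethylsilyl chloride, CC(C)(C)[Si](C)(C)Cl
Why: Kinetic deprotonation of the vinylogous ester at the alpha' methylene by the hindered amide base at low temperature (Stork–Danheiser enolate chemistry) gives the cross-conjugated dienolate, and O-silylation in the presence of the polar cosolvent (silyl enol ether formation) fixes the 1-aryloxy-3-silyloxy-1,3-diene.

Step 7
Reactants: 13 hept-1-yn-3-ol (racemic)
Product: 14 hept-1-yn-3-one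
Conditions: Dess–Martin periodinane, CH2Cl2, 0 °C → rt
Reagents that add atoms: none
Why: Dess–Martin oxidation converts the secondary propargylic alcohol into the ynone under non-basic, non-nucleophilic conditions that leave the Michael acceptor untouched; the volatile product is best carried on as a concentrated solution.

Step 8
Reactants: 14 hept-1-yn-3-one
Product: 15 2-butyl-2-ethynyl-1,3-dioxolane
Conditions: Me3SiOCH2CH2OSiMe3, Me3SiOSO2CF3 (cat.), CH2Cl2, –78 → –20 °C
Reagents that add atoms: 1,2-bis(trimethylsilyloxy)ethane, C[Si](C)(C)OCCO[Si](C)(C)C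
Why: Noyori ketalization (silyl triflate-catalysed acetalization with the bis-silyl glycol ether) runs cold, water-free and without a free alcohol nucleophile, so that 1,2-addition at the carbonyl should outrun conjugate addition to the ynone.

Step 9
Reactants: 15 2-butyl-2-ethynyl-1,3-dioxolane
Product: 17 methyl 3-(2-butyl-1,3-dioxolan-2-yl)prop-2-ynoate, via lithium acetylide 16 (not isolated)
Conditions: n-BuLi, THF, –78 °C; then ClCO2Me, –78 → 0 °C
Reagents that add atoms: methyl chloroformate, COC(=O)Cl
Why: Deprotonation of the terminal alkyne and C-acylation of the lithium acetylide by the chloroformate (alkoxycarbonylation) is a standard route to alk-2-ynoates, and the ketal is inert to the base.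

Step 10
Reactants: 12 1-[2,4-bis(methoxymethoxy)-6-pentylphenoxy]-3-[(tert-butyldimethylsilyl)oxy]cyclohexa-1,3-diene; 17 methyl 3-(2-butyl-1,3-dioxolan-2-yl)prop-2-ynoate
Product: 19 methyl 2-[2,4-bis(methoxymethoxy)-6-pentylphenoxy]-6-(2-butyl-1,3-dioxolan-2-yl)-4-[(tert-butyldimethylsilyl)oxy]benzoate, via bicyclo[2.2.2]octadiene adduct 18 (not isolated)
Conditions: mesitylene, 2,6-di-tert-butyl-4-methylphenol (trace), sealed tube, argon, 170 °C
Reagents that add atoms: none
Why: Thermal normal-demand Diels–Alder addition of the electron-rich 1,3-dioxygenated diene to the ester-activated alkyne, through a concerted but asynchronous transition state in which the C4'–C5' bond leads, gives the bicyclo[2.2.2]octa-2,5-diene 18, which at the same temperature loses its saturated two-carbon bridge as ethene in a retro-Diels–Alder step and aromatizes without an oxidant; this is the Alder–Rickert reaction, established for 1-alkoxy-3-silyloxycyclohexa-1,3-dienes and alkynoates. Ring B is closed by an intermolecular [4+2] cycloaddition that forms C4'–C5' and C6'–C1' in one operation, and the arene is then released by the [4+2] cycloreversion. The two bridgehead stereocentres of 18 arise as a racemate and are erased on aromatization, so no stereocontrol is needed. The selectivity required is regiochemical: the aryloxy group on C1' and the silyloxy group on C3' both raise the orbital coefficient at C4', the ester makes the alkyne carbon that carries the dioxolane the electrophilic beta position, and the bulky ketal carbon is also the sterically better partner for the unsubstituted C4' terminus, so the ester should end up beside the ether oxygen. The ketone is carried as a dioxolane because a free ynone would polarize the alkyne more strongly than the ester and invert this orientation, and neutral conditions at a temperature kept as low as the cycloaddition allows should limit 1,5-hydrogen shifts that would scramble the diene.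

Step 11
Reactants: 19 methyl 2-[2,4-bis(methoxymethoxy)-6-pentylphenoxy]-6-(2-butyl-1,3-dioxolan-2-yl)-4-[(tert-butyldimethylsilyl)oxy]benzoate
Product: 21 methyl 2-[2,4-bis(methoxymethoxy)-6-pentylphenoxy]-6-(2-butyl-1,3-dioxolan-2-yl)-4-methoxybenzoate, via cesium phenolate 20 (not isolated)
Conditions: CsF, MeI, DMF, rt
Reagents that add atoms: iodomethane, CI
Why: Fluoride cleaves the aryl silyl ether and the resulting cesium phenolate is methylated in the same flask by SN2 reaction with iodomethane (Williamson ether synthesis), while the methyl ester, the dioxolane and the methoxymethyl ethers are inert to these weakly basic conditions.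

Step 12
Reactants: 21 methyl 2-[2,4-bis(methoxymethoxy)-6-pentylphenoxy]-6-(2-butyl-1,3-dioxolan-2-yl)-4-methoxybenzoate
Product: 22 methyl 2-(2,4-dihydroxy-6-pentylphenoxy)-4-methoxy-6-pentanoylbenzoate (CNP0313056.0)
Conditions: HCl, MeOH–H2O (9:1), 45 °C
Reagents that add atoms: water, O
Why: Acid-catalysed acetal cleavage removes both methoxymethyl ethers (the methoxymethyl cation is trapped by methanol as dimethoxymethane, so formaldehyde cannot alkylate electron-rich ring A) and hydrolyses the dioxolane to the ketone, whereas the doubly ortho-substituted methyl ester, the aryl methyl ether and the diaryl ether should survive dilute acid at this temperature.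

**Compound list**

1 | olivetol (5-pentylbenzene-1,3-diol) | CCCCCc1cc(O)cc(O)c1 | starting material
2 | [(2,4-dihydroxy-6-pentylphenyl)methylidene]dimethyliminium chloride | CCCCCc1cc(O)cc(O)c1C=[N+](C)C.[Cl-] | intermediate
3 | 2,4-dihydroxy-6-pentylbenzaldehyde | CCCCCc1cc(O)cc(O)c1C=O | intermediate
4 | disodium 4-formyl-5-pentylbenzene-1,3-diolate | CCCCCc1cc([O-])cc([O-])c1C=O.[Na+].[Na+] | intermediate
5 | 2,4-bis(methoxymethoxy)-6-pentylbenzaldehyde | CCCCCc1cc(OCOC)cc(OCOC)c1C=O | intermediate
6 | 2,4-bis(methoxymethoxy)-6-pentylphenyl formate | CCCCCc1cc(OCOC)cc(OCOC)c1OC=O | intermediate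
7 | 2,4-bis(methoxymethoxy)-6-pentylphenol | CCCCCc1cc(OCOC)cc(OCOC)c1O | intermediate
8 | cyclohexane-1,3-dione | O=C1CCCC(=O)C1 | starting material
9 | 3-chlorocyclohex-2-en-1-one | O=C1C=C(Cl)CCC1 | intermediate
10 | 3-[2,4-bis(methoxymethoxy)-6-pentylphenoxy]cyclohex-2-en-1-one | CCCCCc1cc(OCOC)cc(OCOC)c1OC1=CC(=O)CCC1 | intermediate
11 | lithium 5-[2,4-bis(methoxymethoxy)-6-pentylphenoxy]cyclohexa-1,5-dien-1-olate (cross-conjugated alpha' dienolate of 10) | CCCCCc1cc(OCOC)cc(OCOC)c1OC1=CC([O-])=CCC1.[Li+] | intermediate
12 | 1-[2,4-bis(methoxymethoxy)-6-pentylphenoxy]-3-[(tert-butyldimethylsilyl)oxy]cyclohexa-1,3-diene | CCCCCc1cc(OCOC)cc(OCOC)c1OC1=CC(O[Si](C)(C)C(C)(C)C)=CCC1 | intermediate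
13 | hept-1-yn-3-ol (racemic) | CCCCC(O)C#C | starting material
14 | hept-1-yn-3-one | CCCCC(=O)C#C | intermediate
15 | 2-butyl-2-ethynyl-1,3-dioxolane | CCCCC1(C#C)OCCO1 | intermediate
16 | lithium (2-butyl-1,3-dioxolan-2-yl)ethynide | CCCCC1(C#[C-])OCCO1.[Li+] | intermediate
17 | methyl 3-(2-butyl-1,3-dioxolan-2-yl)prop-2-ynoate | COC(=O)C#CC1(CCCC)OCCO1 | intermediate
18 | methyl 1-[2,4-bis(methoxymethoxy)-6-pentylphenoxy]-3-(2-butyl-1,3-dioxolan-2-yl)-5-[(tert-butyldimethylsilyl)oxy]bicyclo[2.2.2]octa-2,5-diene-2-carboxylate (racemic) | CCCCCc1cc(OCOC)cc(OCOC)c1OC12CCC(C(O[Si](C)(C)C(C)(C)C)=C1)C(C1(CCCC)OCCO1)=C2C(=O)OC | intermediate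
19 | methyl 2-[2,4-bis(methoxymethoxy)-6-pentylphenoxy]-6-(2-butyl-1,3-dioxolan-2-yl)-4-[(tert-butyldimethylsilyl)oxy]benzoate | CCCCCc1cc(OCOC)cc(OCOC)c1Oc1cc(O[Si](C)(C)C(C)(C)C)cc(C2(CCCC)OCCO2)c1C(=O)OC | intermediate
20 | cesium 3-[2,4-bis(methoxymethoxy)-6-pentylphenoxy]-5-(2-butyl-1,3-dioxolan-2-yl)-4-(methoxycarbonyl)phenolate | CCCCCc1cc(OCOC)cc(OCOC)c1Oc1cc([O-])cc(C2(CCCC)OCCO2)c1C(=O)OC.[Cs+] | intermediate
21 | methyl 2-[2,4-bis(methoxymethoxy)-6-pentylphenoxy]-6-(2-butyl-1,3-dioxolan-2-yl)-4-methoxybenzoate | CCCCCc1cc(OCOC)cc(OCOC)c1Oc1cc(OC)cc(C2(CCCC)OCCO2)c1C(=O)OC | intermediate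
22 | methyl 2-(2,4-dihydroxy-6-pentylphenoxy)-4-methoxy-6-pentanoylbenzoate | CCCCCc1cc(O)cc(O)c1Oc1cc(OC)cc(C(=O)CCCC)c1C(=O)OC | target

**Step count**

Total step count: 12.
Longest linear sequence: 8 steps (steps 1, 2, 3, 5, 6, 10, 11, 12, from olivetol).

**Steps most likely to fail**

Step 10. The cycloaddition may be slow because the alkyne carries a quaternary ketal carbon and the diene terminus carries a bulky aryloxy group. Prolonged heating may then allow 1,5-hydrogen shifts in the diene, which would leak into the regioisomeric arene, or thermal loss of the silyl enol ether. Fallback: set out from 12 and use the symmetrical, much more reactive dimethyl but-2-ynedioate, so that regiochemistry in the cycloaddition no longer matters and the two carbonyl groups are told apart afterwards.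
- Heating 12 with the diester in toluene should give, through dimethyl 1-[2,4-bis(methoxymethoxy)-6-pentylphenoxy]-5-[(tert-butyldimethylsilyl)oxy]bicyclo[2.2.2]octa-2,5-diene-2,3-dicarboxylate F1 and loss of ethene, dimethyl 3-[2,4-bis(methoxymethoxy)-6-pentylphenoxy]-5-[(tert-butyldimethylsilyl)oxy]phthalate F2.
- CsF and MeI in DMF, as in step 11, should give dimethyl 3-[2,4-bis(methoxymethoxy)-6-pentylphenoxy]-5-methoxyphthalate F3.
- One equivalent of LiOH in THF–H2O should saponify the ester that is meta to both oxygens and flanked by a ring hydrogen (less hindered and more electrophilic), giving 3-[2,4-bis(methoxymethoxy)-6-pentylphenoxy]-5-methoxy-2-(methoxycarbonyl)benzoic acid F4.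
- Amide coupling with MeNHOMe·HCl (EDC·HCl, i-Pr2NEt, CH2Cl2) should give the Weinreb amide methyl 2-[2,4-bis(methoxymethoxy)-6-pentylphenoxy]-4-methoxy-6-[methoxy(methyl)carbamoyl]benzoate F5.
- BuMgCl in THF at –20 °C should give methyl 2-[2,4-bis(methoxymethoxy)-6-pentylphenoxy]-4-methoxy-6-pentanoylbenzoate F6.
- The conditions of step 12 then cleave the two methoxymethyl ethers, and the route comes back at 22.

Step 6. Deprotonation may partly occur at the gamma methylene or the enolate may equilibrate to the linearly conjugated isomer, and the dienol ether may hydrolyse during isolation. Fallback: the diene is neither isolated nor purified and no silyl group is carried forward.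
- Setting out from 10, the enone is added to premixed LiN(i-Pr)2 and Me3SiCl in THF at –78 °C (internal quench), so that the kinetic enolate 11 is trapped at once as 1-[2,4-bis(methoxymethoxy)-6-pentylphenoxy]-3-[(trimethylsilyl)oxy]cyclohexa-1,3-diene F7.
- After exchange of the solvent for mesitylene and filtration, the crude diene is heated with 17 as in step 10. Through methyl 1-[2,4-bis(methoxymethoxy)-6-pentylphenoxy]-3-(2-butyl-1,3-dioxolan-2-yl)-5-[(trimethylsilyl)oxy]bicyclo[2.2.2]octa-2,5-diene-2-carboxylate F8 this should give methyl 2-[2,4-bis(methoxymethoxy)-6-pentylphenoxy]-6-(2-butyl-1,3-dioxolan-2-yl)-4-[(trimethylsilyl)oxy]benzoate F9.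
- The crude aryl silyl ether is treated with CsF and MeI in DMF, which returns to the route at phenolate 20 and hence at 21.

Step 8. The terminal ynone may undergo conjugate addition of the glycol component or oligomerize under the acid catalyst, and material may be lost by evaporation. Fallback: the alkyne terminus is capped with silicon before the ketone exists.
- Setting out from 13, n-BuLi (2 equiv) in THF gives dilithium hept-1-yn-1-id-3-olate F10, and Me3SiCl (2 equiv) converts it into trimethyl{[1-(trimethylsilyl)hept-1-yn-3-yl]oxy}silane F11.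
- Dilute aqueous acid on work-up cleaves only the O–Si bond to give 1-(trimethylsilyl)hept-1-yn-3-ol F12.
- Dess–Martin oxidation gives the non-volatile 1-(trimethylsilyl)hept-1-yn-3-one F13, whose silylated terminus is shielded from nucleophiles.
- Ethane-1,2-diol with TsOH (cat.) in benzene under Dean–Stark conditions should give [(2-butyl-1,3-dioxolan-2-yl)ethynyl]trimethylsilane F14.
- K2CO3 in MeOH removes the C-silyl group and comes back to the route at 15.

**Further compounds**

F1 | step 10 | dimethyl 1-[2,4-bis(methoxymethoxy)-6-pentylphenoxy]-5-[(tert-butyldimethylsilyl)oxy]bicyclo[2.2.2]octa-2,5-diene-2,3-dicarboxylate (racemic) | CCCCCc1cc(OCOC)cc(OCOC)c1OC12CCC(C(O[Si](C)(C)C(C)(C)C)=C1)C(C(=O)OC)=C2C(=O)OC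
F2 | step 10 | dimethyl 3-[2,4-bis(methoxymethoxy)-6-pentylphenoxy]-5-[(tert-butyldimethylsilyl)oxy]phthalate | CCCCCc1cc(OCOC)cc(OCOC)c1Oc1cc(O[Si](C)(C)C(C)(C)C)cc(C(=O)OC)c1C(=O)OC
F3 | step 10 | dimethyl 3-[2,4-bis(methoxymethoxy)-6-pentylphenoxy]-5-methoxyphthalate | CCCCCc1cc(OCOC)cc(OCOC)c1Oc1cc(OC)cc(C(=O)OC)c1C(=O)OC
F4 | step 10 | 3-[2,4-bis(methoxymethoxy)-6-pentylphenoxy]-5-methoxy-2-(methoxycarbonyl)benzoic acid | CCCCCc1cc(OCOC)cc(OCOC)c1Oc1cc(OC)cc(C(=O)O)c1C(=O)OC
F5 | step 10 | methyl 2-[2,4-bis(methoxymethoxy)-6-pentylphenoxy]-4-methoxy-6-[methoxy(methyl)carbamoyl]benzoate | CCCCCc1cc(OCOC)cc(OCOC)c1Oc1cc(OC)cc(C(=O)N(C)OC)c1C(=O)OC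
F6 | step 10 | methyl 2-[2,4-bis(methoxymethoxy)-6-pentylphenoxy]-4-methoxy-6-pentanoylbenzoate | CCCCCc1cc(OCOC)cc(OCOC)c1Oc1cc(OC)cc(C(=O)CCCC)c1C(=O)OC
F7 | step 6 | 1-[2,4-bis(methoxymethoxy)-6-pentylphenoxy]-3-[(trimethylsilyl)oxy]cyclohexa-1,3-diene | CCCCCc1cc(OCOC)cc(OCOC)c1OC1=CC(O[Si](C)(C)C)=CCC1
F8 | step 6 | methyl 1-[2,4-bis(methoxymethoxy)-6-pentylphenoxy]-3-(2-butyl-1,3-dioxolan-2-yl)-5-[(trimethylsilyl)oxy]bicyclo[2.2.2]octa-2,5-diene-2-carboxylate (racemic) | CCCCCc1cc(OCOC)cc(OCOC)c1OC12CCC(C(O[Si](C)(C)C)=C1)C(C1(CCCC)OCCO1)=C2C(=O)OC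
F9 | step 6 | methyl 2-[2,4-bis(methoxymethoxy)-6-pentylphenoxy]-6-(2-butyl-1,3-dioxolan-2-yl)-4-[(trimethylsilyl)oxy]benzoate | CCCCCc1cc(OCOC)cc(OCOC)c1Oc1cc(O[Si](C)(C)C)cc(C2(CCCC)OCCO2)c1C(=O)OC
F10 | step 8 | dilithium hept-1-yn-1-id-3-olate (racemic) | CCCCC([O-])C#[C-].[Li+].[Li+]
F11 | step 8 | trimethyl{[1-(trimethylsilyl)hept-1-yn-3-yl]oxy}silane (racemic) | CCCCC(O[Si](C)(C)C)C#C[Si](C)(C)C
F12 | step 8 | 1-(trimethylsilyl)hept-1-yn-3-ol (racemic) | CCCCC(O)C#C[Si](C)(C)C
F13 | step 8 | 1-(trimethylsilyl)hept-1-yn-3-one | CCCCC(=O)C#C[Si](C)(C)C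
F14 | step 8 | [(2-butyl-1,3-dioxolan-2-yl)ethynyl]trimethylsilane | CCCCC1(C#C[Si](C)(C)C)OCCO1
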